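A small charge of reagent, 0.500 mM in amber, meets 1.0 mM of substrate, so reagent is the limiting reagent there. Each substrate unit can take up to four reagent units in turn, and the question is where the middle member stands at the end.

in all of them: substrate 1.0 mM; time 1.0 min

| run | reagent |
|---|---|
| amber | 0.500 mM |
| ochre | 1.00 mM |
| grey | 2.00 mM |
| teal | 4.00 mM |

    substrate + reagent → single product + by-product (k1 = 25.7 M⁻¹ s⁻¹)
    reagent + single product → bis adduct + by-product (k2 = 18.2 M⁻¹ s⁻¹)
    reagent + bis adduct → tris adduct + by-product (k3 = 39.1 M⁻¹ s⁻¹)
    reagent + tris adduct → tetra adduct + by-product (k4 = 9.40 M⁻¹ s⁻¹)
    substrate + bis adduct ⇌ idle adduct, settled at all times (K5 = 340 M⁻¹)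

1. [bis adduct] (only what is free in solution) at the end for amber, ochre, grey, teal, in this order
2. the shape of the row from first to last (rises all the way / falls all the way / rises, then falls / falls, then rises / hardly changes)

- percent here means substrate units held: one idle adduct counts as two
- what is said of bis adduct includes idle adduct
- in an amount of bis adduct, one idle adduct counts as one bis adduct
- the concentration of bis adduct that is asked is that of its free form alone
- "hardly changes" means that all values lie within two and a half points (for a concentration: within two and a half percent of the largest)
- run time (amber): 1.0 min

In the first instants, step one is the consumer of reagent. Its constant k, multiplied by the charged substrate S, becomes a time: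

τ = ln(2) / (k × S) = 0.450 min

This τ is the reagent half-life against the charged substrate. It contains no reagent charge, and S is 1.0 mM in amber, ochre, grey and teal, so my reckoning uses one τ for them. Amber's substrate has a longer half-life, 0.90 min. Teal's substrate has a shorter one, 0.112 min.

In the middle, single product takes over part of the reagent traffic. It takes up reagent with the constant 18.2 M⁻¹ s⁻¹, and the constant of bis adduct is twice as large, at 39.1 M⁻¹ s⁻¹. Each unit short of tetra adduct still offers reagent a site, so my reckoning keeps τ. Idle adduct holds back some bis adduct: with 0.34 as the binding strength at the charged substrate, the free form starts at 74.6 % of bis adduct, and that share grows as substrate goes.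

At the end, τ gives the reagent left, and from it an exposure X, the charged ratio of reagent to substrate times the share spent:

reagent left = 21.4 %

X = 0.393, 0.786, 1.57, 3.14 for amber, ochre, grey, teal

Substrate left is then e^(−X). Every step uses reagent, so on the scale of X step one runs at unit speed, step two at 0.708 and step three at 1.52. A chain of first-order steps has a standard solution (the Bateman equation), and with idle adduct set aside it gives for bis adduct:

bis adduct = 0.0359 mM, 0.0947 mM, 0.167 mM, 0.135 mM for amber, ochre, grey, teal

So my reckoning gives a row that rises, then falls.

The forecast gives 0.031 mM, 0.086 mM, 0.167 mM and 0.124 mM, a row that rises, then falls. Its ground is that the fast third step “puts the peak near two equivalents”. Its shape is the one reckoned here.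

The simulation gives 0.0316 mM, 0.0912 mM, 0.168 mM and 0.119 mM, so the row rises, then falls. The reading turns at 2.4 mM of reagent. Amber ends with 23 % of its reagent and 66.3 % of its substrate, where τ gave 21.4 % and 67.5 %. Teal, with the same τ, was reckoned at 21.4 % of its reagent and 4.33 % of its substrate, and it ends with 3.26 % of substrate and 33 % of reagent.

(The rate constants stand for no real mixture.)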